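Settle 4 questions before charging 3 flasks: which one leads, and how much target each holds at the end.

all flasks: free enzyme 19 µM

|  | starting material | second substrate | remark | time |
|---|---|---|---|---|
| gamma | 0.19 M | 0.095 M | run made earlier |  |
| epsilon | 0.19 M | 0.048 M | run made earlier |  |
| alpha | 0.19 M | 0.19 M | run made earlier |  |
| east | 0.19 M | 0.0950 M (fed, over 8.0 d) | all else is in the flask from the start; the feed brings no volume worth counting | 20 d |
| south-west | 0.19 M (fed, over 8.0 d) | 0.0950 M | all else is in the flask from the start; the feed brings no volume worth counting | 20 d |
| west | 0.19 M | 0.0950 M | everything together at the start | 20 d |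

1. which flask leads in amount of target, in percent of the starting material charged ("all alike" within 1.5 percentage points) (east / south-west / west / all alike)
2. how much target is there at the end, in percent of the starting material charged: east
3. how much target is there at the end, in percent of the starting material charged: south-west
4. how much target is there at the end, in percent of the starting material charged: west

| gamma: time / d | gamma: target / % | epsilon: time / d | epsilon: target / % | alpha: time / d | alpha: target / % |
|---|---|---|---|---|---|
| 1.04 | 38.2 | 1.04 | 19.0 | 0.625 | 67.0 |
| 1.67 | 38.8 | 1.67 | 19.3 | 1.67 | 71.5 |
| 2.00 | 37.3 | 2.00 | 20.3 | 3.00 | 71.5 |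
| 3.00 | 38.3 | 3.00 | 20.8 | 5.00 | 70.1 |
| 5.00 | 37.5 | 5.00 | 19.5 | 8.00 | 71.1 |
| 8.00 | 37.8 | 8.00 | 19.2 | 10.0 | 69.3 |
| 12.0 | 38.3 | 12.0 | 19.2 | 12.0 | 71.0 |

(scatter of a reading: 0.5 percentage points)



Read the plateaus first. Target stands flat from 1.67 d onward in gamma, epsilon and alpha, so take the readings at 12.0 d, convert them to molar and divide by the second substrate charged. In gamma 76.6% of the second substrate charged ends as target; call this fraction the capture share. Epsilon reads 76.0% and alpha 71.0%, while the charge changes by a factor of 3.96. So the share is not constant: alpha reads 5.6 percentage points under gamma, against a scatter of 0.5 points on a reading. Read this as a route to target that levels off at high [second substrate], beside another route that takes the rest.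

Decide on that basis. West repeats gamma, which gives 38.3% of the starting material charged. In east the second substrate arrives at 0.0119 M d⁻¹, which is less than the 0.0698 M d⁻¹ of target gamma made on average up to 1.04 d, so [second substrate] stays low in east and gamma's share serves there as the low estimate. In south-west the starting material arrives at 0.0238 M d⁻¹, which is less than the 0.204 M d⁻¹ alpha made on average up to 0.625 d. So in south-west [second substrate] waits for the feed and stays open to the other route. Expect south-west well under west, and east level with west or above it.

The forecast differs on east: it names west as leader, with 2.3% in east, 5.5% in south-west and 38% in west, holding that “the enzyme is dying rather than the reaction balancing”.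

East ends at 40.9%, south-west at 16.3% and west at 38.1%, so east leads.

    starting material + free enzyme ⇌ first complex (K = 9.30 M⁻¹, k = 7.50 M⁻¹ s⁻¹)
    first complex → loaded enzyme + first product (k = 2.00 s⁻¹)
    second substrate + loaded enzyme ⇌ second complex (K = 8.80 M⁻¹, k = 5.50 M⁻¹ s⁻¹)
    second complex → free enzyme + target (k = 0.970 s⁻¹)
    second substrate → decomposed reagent (k = 1.40 × 10⁻⁵ s⁻¹)

East's capture share comes to 81.7%, higher than the 76.6% of gamma, and [second substrate] stands at 0% of its charge at 20.0 d. Carry that share to a neighbouring flask, east with 0.024 M of second substrate: it reckons 10.3% of the starting material charged. That flask gives 10.3%, with second substrate, the limiting reagent, at 0% of its charge and starting material at 89.6%.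

The numbers in the tables were computed from invented constants.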